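**Strategy in one sentence.** The furan ring of furfural supplies C1–C4; a titanium/tartrate kinetic resolution with Achmatowicz ring expansion (step 2) turns the furyl carbinol into a pyranone template that fixes the Z-alkene, masks O5 as the ring oxygen and holds C1 at the aldehyde level, and the template is cleaved in the last step by chlorite oxidation of the lactol.

## Analysis of the target

The target is an open C12 chain (atom locants C1 = CO2H to C12 = CH3; bare numbers are compounds): a (Z)-C2=C3 enoic acid, an acetoxy group at C4 (S), a free hydroxyl at C5 (R), a trans-oxirane across C6–C7 (6R,7S), a ketone at C8, a second acetoxy group at C9 (R) and a propyl tail; the oxirane is its only ring. In Fischer terms O4/O5 are threo, O5 and the oxirane oxygen at C6 are erythro, and the oxirane is trans; C9 is cut off from this array by the C8 carbonyl, so it cannot be relayed and is best bought. The sensitive groups are the α,β-epoxy ketone (hydride, base, hard nucleophiles), the C9 acetoxy ketone (epimerisable α′-hydrogen), the C4 acetate next to the free O5 hydroxyl (1,2-acyl migration) and the (Z)-5-hydroxy-2-enoic acid, which can lactonise to a 5,6-dihydropyran-2-one or isomerise to E. The difficulty is therefore differentiation and timing: of three secondary oxygens (O4, O5, O9) exactly two are acetylated, the acid must be freed last without ester hydrolysis, and the C8 ketone must never meet a hydride. The feature the route exploits is the array C1(=O)–C2=C3(Z)–C4(O)–C5(OH): O5 and C1 are 1,5-related across a cis double bond, so the target is the ring-opened, oxidised form of a 3,6-dihydro-2H-pyran-6-ol whose ring atoms are O5, C1, C2, C3, C4 and C5. That lactol is the reduction product of an Achmatowicz pyranone, which comes from a 2-furyl carbinol whose four furan carbons are C1–C4 and whose carbinol carbon is C5. Inside the ring the Z geometry is fixed, O5 is the ring oxygen so only O4 can be acylated, C1 waits at the aldehyde level, and the C4 carbonyl is reduced under control of the ring.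

## Retrosynthetic reasoning

**17 ⇒ 15.** The O5–H and C1(=O)OH groups are reconnected to the lactol ring of 15 (ring-chain tautomer 16). Forward, a Pinnick oxidation acts on the open hydroxy-enal, so O5 and the acid appear together, under buffered conditions that two acetates and the epoxy ketone tolerate. No ester has to be hydrolysed and the Z geometry is inherited from the ring.

**15 ⇒ 14 ⇒ 13.** The lactol hydroxyl is carried as a silyl acetal (14). The two C–O bonds of the oxirane are then cut to give E-enone 13. The oxirane is made late because it is the most fragile unit, and by a catalyst-controlled nucleophilic epoxidation because only the C6=C7 bond is conjugated to a carbonyl. The forward reaction must add oxygen to one face of an E-enone beside two acetates.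

**13 ⇒ 7 + 12.** The C6=C7 bond is cut by cross-metathesis into vinyl pyran 7 and vinyl ketone 12. This is the convergent cut: it delivers C7–C12 with the C8 ketone and the bought C9 stereocentre in one piece, and it does so after every hydride step.

**12 ⇒ 11 ⇒ 9 ⇒ 8.** The C7–C8 bond is cut by an acyl Stille coupling of acid chloride 11 with a vinyl donor. Acid chloride 11 goes back through acid 10 to hydroxy acid 9, and 9 to D-norvaline 8 by diazotisation with retention. C9 is thus bought.

**7 ⇒ 6 ⇒ 5.** The C4–O bond is traced to the trans-alcohol 6 by a Mitsunobu inversion that delivers the acetate, and 6 to pyranone 5 by a Luche reduction directed by the ring. O5 needs no protecting group because it is the ring oxygen.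

**5 ⇒ 4 ⇒ 2 (key).** The pyranone ring of 4 is traced to the furan of 2 via the open ene-dione 3. Forward, the oxidative ring expansion must convert the furan into C1 (aldehyde level), the Z-C2=C3 alkene and the C4 ketone. Run as a Sharpless-type kinetic resolution, it also selects the C5 configuration from racemic 2.

**2 ⇒ 1.** The C5–C6 bond is cut by a Grignard disconnection to furfural 1 and a vinyl nucleophile.

## Alternatives that were turned down

**Alternative 1:** the textbook route, an open-chain assembly. Disconnections at C2=C3 (Still–Gennari olefination) and C6=C7 (Horner–Wadsworth–Emmons olefination), then nucleophilic epoxidation of the enone; the key intermediate would be the protected dienoate A1 (allyl ester, O5 as a triethylsilyl ether). It was turned down for these reasons: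
- C4 and C5 must come from the chiral pool or a dihydroxylation and then be told apart, although O4 and O5 are nearly equivalent in an open chain.
- The Z-enoate lactonises onto O5 as soon as O5 is uncovered.
- The last step is an ester cleavage next to two acetates, and a palladium-mediated allyl ester cleavage can ionise the C4 allylic acetate of A1.
- No single step removes more than one problem, and the count would be roughly fifteen steps or more.

**Alternative 2:** oxirane-forming fragment union. Disconnection of C6–C7 and C6–O: a Darzens-type (or sulfonium ylide) condensation of aldehyde A2 with bromo ketone A3 would form the C6–C7 bond, close the oxirane and set C6 and C7 at once, giving 14 directly. It was turned down for these reasons: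
- A2 is an α-alkoxy aldehyde with a β-acetoxy group and loses acetate by E1cB under the base required.
- In A3 the C9 hydrogen is about as acidic as the C7 hydrogens, so epimerisation and wrong-side enolisation compete.
- Ketone-stabilised ylides react poorly with enolisable aldehydes.
- The facial choice at C6 would rest on an uncontrolled Felkin/chelate balance.
- A2 costs more steps than 7.

**Alternative 3:** reagent-controlled allylboration at C4–C5. A Brown-type (Z)-γ-alkoxyallylboration of epoxy aldehyde A4 would set C4 and C5 as the syn pair in one step and give A5; acryloylation of O5 and ring-closing metathesis would then give lactone A6. It was turned down for these reasons: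
- A4 carries the C8 ketone beside the aldehyde and is an epimerisable epoxy aldehyde.
- O4 arrives as an ether that must later be exchanged for an acetate next to the epoxy ketone.
- A6 can only be opened by hydrolysis, which the acetates and the epoxy ketone would not survive.
- Two stereocentres are won but the endgame stays unsolved.

Key step: step 2

Assumptions: the silyl acetal made in step 3 is drawn as the 2,6-trans anomer expected to predominate; this acetal carbon (C1 of the target) loses its configuration in step 11. The CIP descriptor of the ring carbon that is C5 of the target changes from S (4–7, 13) to R (14–17) by a priority change only; its geometry is never touched after step 2.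

## Steps

Step 1
Reactants: 1 furfural
Product: 2 rac-1-(furan-2-yl)prop-2-en-1-ol
Conditions: CH2=CHMgBr (1.1 equiv), THF, −20 → 0 °C; quench with H2O
Reagents that add atoms: vinylmagnesium bromide, C=C[Mg]Br
Why: Grignard 1,2-addition to an aromatic aldehyde forms the C5–C6 bond; C5 is formed racemic and is resolved in step 2; the acid-sensitive product is worked up without acid.

Step 2
Reactants: 2 rac-1-(furan-2-yl)prop-2-en-1-ol
Product: 4 (2S)-2-ethenyl-6-hydroxy-2H-pyran-3(6H)-one (both anomers), via ene-dione (2Z,5S)-5-hydroxy-4-oxohepta-2,6-dienal 3 (not isolated)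
Conditions: Ti(OiPr)4 (0.2 equiv), L-(+)-DIPT (0.24 equiv), TBHP (0.5 equiv, in decane), 4 Å MS, CH2Cl2, −20 °C; aq tartaric acid work-up
Reagents that add atoms: tert-butyl hydroperoxide, CC(C)(C)OO
Why: This is the titanium/tartrate kinetic resolution of a 2-furyl carbinol with concomitant Achmatowicz ring expansion, a known reaction of this substrate class. The carbinol exchanges onto the tetravalent titanium–tartrate complex, the bound tert-butyl peroxide transfers oxygen to the furan C2=C3 bond allylic to the carbinol, and the oxidised furan opens to the cis-ene-dione 3, in which furan C2 has become the C4 ketone, furan C5 the C1 aldehyde and furan C3=C4 the Z-C2=C3 alkene. The O5 hydroxyl then adds to the C1 aldehyde (6-exo-trig hemiacetalisation) and closes the six-membered lactol ring of 4. No permanent stereocentre is created; the configuration at C5 is selected, because with L-(+)-DIPT the (S)-enantiomer of 2 presents its furan as the matched π-system, as simple 2-furyl alkyl carbinols do, and the (R)-enantiomer is left behind. The second selectivity needed is furan over vinyl: the vinyl group is a monosubstituted alkene, the slowest class in this epoxidation, and in the (S)-enantiomer it is also the mismatched π-system. Half an equivalent of oxidant keeps the conversion below one half so that the optical purity of 4 should not be eroded. In this one operation the template ring is built, C1 reaches the aldehyde level, the Z-alkene is fixed, O5 is set apart from the future O4, and the absolute configuration is chosen.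

Step 3
Reactants: 4 (2S)-2-ethenyl-6-hydroxy-2H-pyran-3(6H)-one
Product: 5 (2S,6S)-6-[(tert-butyldimethylsilyl)oxy]-2-ethenyl-2H-pyran-3(6H)-one
Conditions: TBSCl, imidazole, CH2Cl2, −20 → 0 °C
Reagents that add atoms: tert-butyldimethylsilyl chloride, CC(C)(C)[Si](C)(C)Cl
Why: Silylation of the lactol hydroxyl should give mainly the 2,6-trans acetal (axial silyloxy group, anomeric effect); a weak base and low temperature are used because the hydrogen at C5 is α to the ketone and allylic.

Step 4
Reactants: 5 (2S,6S)-6-[(tert-butyldimethylsilyl)oxy]-2-ethenyl-2H-pyran-3(6H)-one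
Product: 6 (2S,3R,6S)-6-[(tert-butyldimethylsilyl)oxy]-2-ethenyl-3,6-dihydro-2H-pyran-3-ol
Conditions: NaBH4, CeCl3·7H2O, MeOH/CH2Cl2, −78 °C
Reagents that add atoms: none
Why: Luche 1,2-reduction of the enone; hydride should add to the C4 carbonyl anti to the axial anomeric silyloxy group and give the alcohol trans to the vinyl group (4R); no other carbonyl is present at this stage.

Step 5
Reactants: 6 (2S,3R,6S)-6-[(tert-butyldimethylsilyl)oxy]-2-ethenyl-3,6-dihydro-2H-pyran-3-ol
Product: 7 (2S,3S,6S)-6-[(tert-butyldimethylsilyl)oxy]-2-ethenyl-3,6-dihydro-2H-pyran-3-yl acetate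
Conditions: PPh3, DIAD, AcOH, toluene, 0 °C → rt
Reagents that add atoms: acetic acid, CC(=O)O
Why: Mitsunobu reaction with acetic acid as nucleophile: SN2 displacement of the alkoxyphosphonium group inverts C4 to the required (4S) configuration, cis to the C5 substituent, and installs the C4 acetate directly; O5 is the ring oxygen and cannot be acylated.

Step 6
Reactants: 8 D-norvaline
Product: 9 (R)-2-hydroxypentanoic acid
Conditions: NaNO2, 1 M H2SO4, H2O, 0 °C → rt
Reagents that add atoms: water, O
Why: Diazotisation of the α-amino acid; the carboxylate displaces N2 to an α-lactone that water opens, so the double inversion gives the hydroxy acid with retention (C9 of the target, R).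

Step 7
Reactants: 9 (R)-2-hydroxypentanoic acid
Product: 11 (R)-2-acetoxypentanoyl chloride, via (R)-2-acetoxypentanoic acid 10 (not isolated)
Conditions: AcCl (neat), rt; evaporate; then (COCl)2, DMF (cat.), CH2Cl2, 0 °C → rt
Reagents that add atoms: acetyl chloride, CC(=O)Cl; oxalyl chloride, O=C(Cl)C(=O)Cl
Why: O-acetylation followed by acid chloride formation (Vilsmeier-type catalysis by DMF); O-acyl α-hydroxy acid chlorides are configurationally stable under these conditions.

Step 8
Reactants: 11 (R)-2-acetoxypentanoyl chloride
Product: 12 (R)-3-oxohept-1-en-4-yl acetate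
Conditions: Bu3SnCH=CH2, PdCl2(PPh3)2 (3 mol %), BHT (cat.), toluene, 50 °C
Reagents that add atoms: tributyl(vinyl)stannane, C=C[Sn](CCCC)(CCCC)CCCC
Why: Acyl Stille coupling under neutral conditions: oxidative addition of zerovalent palladium (formed in the flask from the divalent palladium precatalyst) into the acyl C–Cl bond, transmetalation and reductive elimination should give the vinyl ketone without touching the acetate or the α′-stereocentre; the ketone is kept cold and used soon.

Step 9
Reactants: 7 (2S,3S,6S)-6-[(tert-butyldimethylsilyl)oxy]-2-ethenyl-3,6-dihydro-2H-pyran-3-yl acetate; 12 (R)-3-oxohept-1-en-4-yl acetate (3 equiv)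
Product: 13 (2S,3S,6S)-2-[(1E,4R)-4-acetoxy-3-oxohept-1-en-1-yl]-6-[(tert-butyldimethylsilyl)oxy]-3,6-dihydro-2H-pyran-3-yl acetate
Conditions: second-generation Hoveyda–Grubbs catalyst (5–10 mol %), CH2Cl2, 40 °C
Reagents that add atoms: none
Why: Olefin cross-metathesis of a terminal allylic ether with an electron-poor vinyl ketone, which dimerises slowly and should give the E-enone; the unstrained ring alkene of 7 is inert; the step forms C6=C7 and brings in the C8 ketone only after all hydride chemistry.

Step 10
Reactants: 13 (2S,3S,6S)-2-[(1E,4R)-4-acetoxy-3-oxohept-1-en-1-yl]-6-[(tert-butyldimethylsilyl)oxy]-3,6-dihydro-2H-pyran-3-yl acetate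
Product: 14 (2R,3S,6S)-2-{(2R,3S)-3-[(2R)-2-acetoxypentanoyl]oxiran-2-yl}-6-[(tert-butyldimethylsilyl)oxy]-3,6-dihydro-2H-pyran-3-yl acetate
Conditions: La(OiPr)3 (10 mol %), (R)-BINOL (10 mol %), Ph3As=O (10 mol %), TBHP (1.5 equiv, in decane), 4 Å MS, THF, rt
Reagents that add atoms: tert-butyl hydroperoxide, CC(C)(C)OO
Why: Catalytic asymmetric Weitz–Scheffer epoxidation of an E-enone: the peroxide bound to trivalent lanthanum adds to C6 and the enolate closes at C7, which keeps the trans geometry. The face (6R,7S) is chosen by the catalyst; (R)-BINOL is the enantiomer expected from the usual sense of this catalyst family to give the (αS,βR) epoxy ketone, to be confirmed on a model enone. Only C6=C7 is conjugated, so the ring alkene is untouched.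

Step 11
Reactants: 14 (2R,3S,6S)-2-{(2R,3S)-3-[(2R)-2-acetoxypentanoyl]oxiran-2-yl}-6-[(tert-butyldimethylsilyl)oxy]-3,6-dihydro-2H-pyran-3-yl acetate
Product: 15 (2R,3S)-2-{(2R,3S)-3-[(2R)-2-acetoxypentanoyl]oxiran-2-yl}-6-hydroxy-3,6-dihydro-2H-pyran-3-yl acetate (both anomers)
Conditions: HF·pyridine, pyridine, THF, 0 °C
Reagents that add atoms: none
Why: Fluoride cleavage of the labile anomeric silyl acetal under buffered, weakly acidic conditions that should leave the acetates and the epoxy ketone intact; O5 stays in the ring, so no acyl migration is possible.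

Step 12
Reactants: 15 (2R,3S)-2-{(2R,3S)-3-[(2R)-2-acetoxypentanoyl]oxiran-2-yl}-6-hydroxy-3,6-dihydro-2H-pyran-3-yl acetate
Product: 17 (2Z,4S,5R)-4-acetoxy-5-{(2R,3S)-3-[(2R)-2-acetoxypentanoyl]oxiran-2-yl}-5-hydroxypent-2-enoic acid (target), via open hydroxy-enal (2Z,4S,5R)-4-acetoxy-5-{(2R,3S)-3-[(2R)-2-acetoxypentanoyl]oxiran-2-yl}-5-hydroxypent-2-enal 16 (not isolated)
Conditions: NaClO2, NaH2PO4, 2-methyl-2-butene, t-BuOH/H2O, 0 °C; extract cold at pH 4
Reagents that add atoms: sodium chlorite, [Na+].[O-]Cl=O
Why: Pinnick oxidation through the ring-chain tautomer, as in the chlorite oxidation of reducing sugars to aldonic acids: the open Z-hydroxy-enal 16 is oxidised to the acid, which frees O5 and C1 together. The Z geometry is inherited from the ring, and the buffer and hypochlorite scavenger protect the epoxy ketone and the acetates.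

## Compound list

1 | furfural (furan-2-carbaldehyde) | O=Cc1ccco1 | starting material
2 | rac-1-(furan-2-yl)prop-2-en-1-ol | OC(C=C)c1ccco1 | intermediate
3 | (2Z,5S)-5-hydroxy-4-oxohepta-2,6-dienal | C=C[C@H](O)C(=O)/C=C\C=O | intermediate (not isolated)
4 | (2S)-2-ethenyl-6-hydroxy-2H-pyran-3(6H)-one, both anomers | C=C[C@H](OC(O)C=C1)C1=O | intermediate
5 | (2S,6S)-6-[(tert-butyldimethylsilyl)oxy]-2-ethenyl-2H-pyran-3(6H)-one | C=C[C@H](O[C@@H](O[Si](C)(C)C(C)(C)C)C=C1)C1=O | intermediate
6 | (2S,3R,6S)-6-[(tert-butyldimethylsilyl)oxy]-2-ethenyl-3,6-dihydro-2H-pyran-3-ol | C=C[C@H](O[C@@H](O[Si](C)(C)C(C)(C)C)C=C1)[C@@H]1O | intermediate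
7 | (2S,3S,6S)-6-[(tert-butyldimethylsilyl)oxy]-2-ethenyl-3,6-dihydro-2H-pyran-3-yl acetate | C=C[C@H](O[C@@H](O[Si](C)(C)C(C)(C)C)C=C1)[C@H]1OC(C)=O | intermediate
8 | D-norvaline, (R)-2-aminopentanoic acid | CCC[C@@H](N)C(=O)O | starting material
9 | (R)-2-hydroxypentanoic acid | CCC[C@@H](O)C(=O)O | intermediate
10 | (R)-2-acetoxypentanoic acid | CCC[C@@H](OC(C)=O)C(=O)O | intermediate (not isolated)
11 | (R)-2-acetoxypentanoyl chloride | CCC[C@@H](OC(C)=O)C(=O)Cl | intermediate
12 | (R)-3-oxohept-1-en-4-yl acetate | CCC[C@@H](OC(C)=O)C(=O)C=C | intermediate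
13 | (2S,3S,6S)-2-[(1E,4R)-4-acetoxy-3-oxohept-1-en-1-yl]-6-[(tert-butyldimethylsilyl)oxy]-3,6-dihydro-2H-pyran-3-yl acetate | CCC[C@@H](OC(C)=O)C(=O)/C=C/[C@H](O[C@@H](O[Si](C)(C)C(C)(C)C)C=C1)[C@H]1OC(C)=O | intermediate
14 | (2R,3S,6S)-2-{(2R,3S)-3-[(2R)-2-acetoxypentanoyl]oxiran-2-yl}-6-[(tert-butyldimethylsilyl)oxy]-3,6-dihydro-2H-pyran-3-yl acetate | CCC[C@@H](OC(C)=O)C(=O)[C@H]1O[C@@H]1[C@H](O[C@@H](O[Si](C)(C)C(C)(C)C)C=C2)[C@H]2OC(C)=O | intermediate
15 | (2R,3S)-2-{(2R,3S)-3-[(2R)-2-acetoxypentanoyl]oxiran-2-yl}-6-hydroxy-3,6-dihydro-2H-pyran-3-yl acetate, both anomers | CCC[C@@H](OC(C)=O)C(=O)[C@H]1O[C@@H]1[C@H](OC(O)C=C2)[C@H]2OC(C)=O | intermediate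
16 | (2Z,4S,5R)-4-acetoxy-5-{(2R,3S)-3-[(2R)-2-acetoxypentanoyl]oxiran-2-yl}-5-hydroxypent-2-enal | CCC[C@@H](OC(C)=O)C(=O)[C@H]1O[C@@H]1[C@H](O)[C@H](/C=C\C=O)OC(C)=O | intermediate (not isolated)
17 | (2Z,4S,5R)-4-acetoxy-5-{(2R,3S)-3-[(2R)-2-acetoxypentanoyl]oxiran-2-yl}-5-hydroxypent-2-enoic acid, i.e. (2Z,4S,5R,6R,7S,9R)-4,9-diacetoxy-6,7-epoxy-5-hydroxy-8-oxododec-2-enoic acid | CCC[C@@H](OC(C)=O)C(=O)[C@H]1O[C@@H]1[C@H](O)[C@H](/C=C\C(=O)O)OC(C)=O | target

## Step count and risk

Total: 12 steps. Longest linear sequence: 9 steps (steps 1–5 and 9–12, from 1 to 17); the branch from 8 adds steps 6–8.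

**Step 2 (key step).** The processes most likely to fail are incomplete discrimination between the enantiomers of 2, slow competing epoxidation of the vinyl group, and isomerisation of the β,γ-unsaturated ketone of 4 into conjugation (or epimerisation at C5) during work-up. Fallback, from 2 back to 4, separating resolution from ring expansion: immobilised Candida antarctica lipase B with vinyl acetate in hexane should acylate the (R)-enantiomer and leave (S)-1-(furan-2-yl)prop-2-en-1-ol F1. F1 is then ring-expanded to 4 under classical Achmatowicz conditions (NBS, NaHCO3, THF/H2O, 0 °C).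

**Step 12.** The ring-closed lactol may dominate and make the oxidation slow. The freed (Z)-5-hydroxy acid may lactonise, the open enal may isomerise to E, and the C4 acetyl group may migrate to O5 once O5 is free. Fallback, from 15 back to 17, oxidising first and opening the ring afterwards: MnO2 in CH2Cl2 should give the lactone (2R,3S)-2-{(2R,3S)-3-[(2R)-2-acetoxypentanoyl]oxiran-2-yl}-6-oxo-3,6-dihydro-2H-pyran-3-yl acetate F2. The unsaturated δ-lactone carbonyl of F2, more reactive than the secondary acetates, is then opened with Me3SnOH in 1,2-dichloroethane at 60 °C, followed by mild acidification.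

**Step 9.** Turnover at the hindered allylic position of 7 may be slow, and 12 may oligomerise or undergo self-metathesis faster than it cross-couples. Fallback, from 7 and 12 back to 13, using a free allylic alcohol as the more reactive partner: Luche reduction of 12 gives (3S,4R)-3-hydroxyhept-1-en-4-yl acetate F3 (its C3 epimer serves equally here). Cross-metathesis of 7 with F3 under the conditions of step 9 gives the allylic alcohol (2S,3S,6S)-2-[(1E,3S,4R)-4-acetoxy-3-hydroxyhept-1-en-1-yl]-6-[(tert-butyldimethylsilyl)oxy]-3,6-dihydro-2H-pyran-3-yl acetate F4. Dess–Martin oxidation of F4 (NaHCO3, CH2Cl2) gives 13.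

**Step 10.** Facial selectivity may be poor if the substrate bias opposes the catalyst. The basic lanthanum alkoxide may also cause acyl transfer, epimerisation at C9 or γ-deprotonation at C5. Fallback, from 7 and 12 back to 14, replacing nucleophilic epoxidation by a hydroxyl-directed one: the (8S) allylic alcohol F4, made through F3 as above, is the matched substrate for a Sharpless epoxidation with Ti(OiPr)4, D-(−)-DIPT and TBHP (4 Å MS, CH2Cl2, −20 °C). This should give the erythro epoxy alcohol F5, the C8-(R)-hydroxy analogue of 14 with the (6S,7R) oxirane, while any (8R) epimer is left behind. Dess–Martin oxidation of F5 gives 14.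

**Step 5.** Elimination of the activated C4 oxygen toward the acidified C5 hydrogen, or SN2′ delivery of acetate, may compete with direct inversion. Fallback, from 5 back to 7, setting C4 by reagent-controlled reduction instead of substitution: Me-CBS oxazaborolidine (its enantiomer chosen for the S configuration at C4) with catecholborane in toluene at −78 °C, with the ring alkene as the large group, should deliver hydride syn to the anomeric silyloxy group, against the substrate bias, and give the cis alcohol (2S,3S,6S)-6-[(tert-butyldimethylsilyl)oxy]-2-ethenyl-3,6-dihydro-2H-pyran-3-ol F6. Acetylation of F6 (Ac2O, pyridine) gives 7.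

## Further compounds

F1 | step 2 | (S)-1-(furan-2-yl)prop-2-en-1-ol | O[C@@H](C=C)c1ccco1
F2 | step 12 | (2R,3S)-2-{(2R,3S)-3-[(2R)-2-acetoxypentanoyl]oxiran-2-yl}-6-oxo-3,6-dihydro-2H-pyran-3-yl acetate | CCC[C@@H](OC(C)=O)C(=O)[C@H]1O[C@@H]1[C@H](OC(=O)C=C2)[C@H]2OC(C)=O
F3 | step 9 | (3S,4R)-3-hydroxyhept-1-en-4-yl acetate | CCC[C@@H](OC(C)=O)[C@@H](O)C=C
F4 | step 9 | (2S,3S,6S)-2-[(1E,3S,4R)-4-acetoxy-3-hydroxyhept-1-en-1-yl]-6-[(tert-butyldimethylsilyl)oxy]-3,6-dihydro-2H-pyran-3-yl acetate | CCC[C@@H](OC(C)=O)[C@@H](O)/C=C/[C@H](O[C@@H](O[Si](C)(C)C(C)(C)C)C=C1)[C@H]1OC(C)=O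
F5 | step 10 | C8-(R)-hydroxy analogue of 14 (8-hydroxy in place of 8-oxo, erythro to the (6S,7R) oxirane) | CCC[C@@H](OC(C)=O)[C@@H](O)[C@H]1O[C@@H]1[C@H](O[C@@H](O[Si](C)(C)C(C)(C)C)C=C2)[C@H]2OC(C)=O
F6 | step 5 | (2S,3S,6S)-6-[(tert-butyldimethylsilyl)oxy]-2-ethenyl-3,6-dihydro-2H-pyran-3-ol | C=C[C@H](O[C@@H](O[Si](C)(C)C(C)(C)C)C=C1)[C@H]1O
A1 | alternative 1 | allyl (2Z,4S,5S,6E,9R)-4,9-diacetoxy-8-oxo-5-[(triethylsilyl)oxy]dodeca-2,6-dienoate | CCC[C@@H](OC(C)=O)C(=O)/C=C/[C@H](O[Si](CC)(CC)CC)[C@H](/C=C\C(=O)OCC=C)OC(C)=O
A2 | alternative 2 | (2R,3S,6S)-6-[(tert-butyldimethylsilyl)oxy]-2-formyl-3,6-dihydro-2H-pyran-3-yl acetate | O=C[C@H](O[C@@H](O[Si](C)(C)C(C)(C)C)C=C1)[C@H]1OC(C)=O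
A3 | alternative 2 | (R)-1-bromo-2-oxohexan-3-yl acetate | CCC[C@@H](OC(C)=O)C(=O)CBr
A4 | alternative 3 | (R)-1-[(2S,3S)-3-formyloxiran-2-yl]-1-oxopentan-2-yl acetate | CCC[C@@H](OC(C)=O)C(=O)[C@H]1O[C@@H]1C=O
A5 | alternative 3 | (R)-1-{(2S,3R)-3-[(1R,2S)-1-hydroxy-2-(methoxymethoxy)but-3-en-1-yl]oxiran-2-yl}-1-oxopentan-2-yl acetate | CCC[C@@H](OC(C)=O)C(=O)[C@H]1O[C@@H]1[C@H](O)[C@H](C=C)OCOC
A6 | alternative 3 | (R)-1-{(2S,3R)-3-[(2R,3S)-3-(methoxymethoxy)-6-oxo-3,6-dihydro-2H-pyran-2-yl]oxiran-2-yl}-1-oxopentan-2-yl acetate | CCC[C@@H](OC(C)=O)C(=O)[C@H]1O[C@@H]1[C@H](OC(=O)C=C2)[C@H]2OCOC
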